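Prostanoid numbering is used (ester carbon C1; ring C8–C12; ketone C9; C–Br C10; carbinol C12). Everything rests on closing the cyclopentenone last, between acyl carbon C9 and vinylic carbon C8, by an intramolecular ketone-forming Stille coupling. The step exploits the C12 carbinol, which carries both partners: its free hydroxyl first steers a trans-hydrostannation that puts tin on C8 and fixes the 7Z exocyclic geometry, and the (E)-2-bromoacryloyl arm (C9–C11) holds C9 cis to C12, so one acylation delivers the cross-conjugated 2-bromo-5-alkylidenecyclopent-2-enone ring. The precursor is an acyclic acid chloride with the C12 silyl ether, the C8 stannane and both complete side chains.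

Key step: step 12

Remark: compounds 1, 2, 5, 8 and 15 and all reagents are taken as catalogue chemicals; C-numbers in the text follow the prostanoid numbering given above.

Step 1
Reactants: 1 2-bromoprop-2-en-1-ol; 2 ethynyl(trimethyl)silane
Product: 3 2-methylidene-4-(trimethylsilyl)but-3-yn-1-ol
Conditions: PdCl2(PPh3)2 (cat.), CuI (cat.), i-Pr2NH, THF, rt
Reagents that add atoms: none
Why: Sonogashira coupling of the vinyl bromide with the terminal alkyne gives the 2-alkynyl allylic alcohol; no stereocentre is formed.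

Step 2
Reactants: 3 2-methylidene-4-(trimethylsilyl)but-3-yn-1-ol
Product: 4 [(2S)-2-[(trimethylsilyl)ethynyl]oxiran-2-yl]methanol
Conditions: Ti(Oi-Pr)4 (cat.), L-(+)-diisopropyl tartrate (cat.), t-BuOOH, 4 Å MS, CH2Cl2, −20 °C
Reagents that add atoms: tert-butyl hydroperoxide, CC(C)(C)OO
Why: Sharpless asymmetric epoxidation of a 2-substituted allylic alcohol; the titanium–L-(+)-tartrate complex should deliver oxygen to the enantioface that gives the (S)-epoxide, whose quaternary carbon becomes C12 (R) of the target.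

Step 3
Reactants: 4 [(2S)-2-[(trimethylsilyl)ethynyl]oxiran-2-yl]methanol; 5 hept-1-yne
Product: 6 (2S)-2-[(trimethylsilyl)ethynyl]dec-4-yne-1,2-diol
Conditions: 5, n-BuLi, THF, −78 °C; BF3·OEt2; then 4, −78 °C (one equivalent of acetylide is consumed by the hydroxyl)
Reagents that add atoms: none
Why: BF3-assisted SN2 alkynylation of the epoxide at its unsubstituted CH2 terminus by the hard lithium acetylide; the C–O bond at the quaternary carbon is not touched, so the configuration is kept.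

Step 4
Reactants: 6 (2S)-2-[(trimethylsilyl)ethynyl]dec-4-yne-1,2-diol
Product: 7 (2S,4Z)-2-[(trimethylsilyl)ethynyl]dec-4-ene-1,2-diol
Conditions: H2 (1 atm), Pd/CaCO3 poisoned with Pb(OAc)2, quinoline, EtOAc, rt
Reagents that add atoms: none
Why: Lindlar-type cis semihydrogenation; syn delivery of H2 sets the Z alkene, and the silyl-capped alkyne next to the quaternary carbinol is shielded and should react much more slowly.

Step 5
Reactants: 8 methyl hex-5-ynoate
Product: 10 methyl (5E)-6-iodohex-5-enoate, via alkenylzirconocene chloride 9 (not isolated)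
Conditions: Cp2Zr(H)Cl, CH2Cl2, rt; then I2, 0 °C
Reagents that add atoms: iodine, II
Why: Hydrozirconation of the terminal alkyne (syn, metal at the terminus) followed by iodinolysis with retention should give the E vinyl iodide; the alkyne reacts far faster than the ester.

Step 6
Reactants: 7 (2S,4Z)-2-[(trimethylsilyl)ethynyl]dec-4-ene-1,2-diol; 10 methyl (5E)-6-iodohex-5-enoate
Product: 12 methyl (5E,9S,11Z)-9-hydroxy-9-(hydroxymethyl)heptadeca-5,11-dien-7-ynoate, via ethynyl diol 11 (not isolated)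
Conditions: K2CO3 (cat.), MeOH, rt; then 10, Pd(PPh3)4 (cat.), CuI (cat.), Et3N, THF, rt
Reagents that add atoms: none
Why: Base-catalysed methanolysis of the alkynyl C–Si bond and Sonogashira coupling in one pot; the vinyl iodide couples with retention, so the 5E geometry is carried over.

Step 7
Reactants: 12 methyl (5E,9S,11Z)-9-hydroxy-9-(hydroxymethyl)heptadeca-5,11-dien-7-ynoate
Product: 13 methyl (5E,7Z,9R,11Z)-9-hydroxy-9-(hydroxymethyl)-8-(tributylstannyl)heptadeca-5,7,11-trienoate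
Conditions: [Cp*RuCl]4 (cat.), Bu3SnH, CH2Cl2, rt
Reagents that add atoms: tributyltin hydride, CCCC[SnH](CCCC)CCCC
Why: Ruthenium-catalysed trans-hydrostannation; a hydrogen bond from the C12 hydroxyl to the chloride on ruthenium steers tin to the proximal alkyne carbon C8, and the anti delivery of H and Sn leaves C6 cis to tin, which sets the 7Z geometry.

Step 8
Reactants: 13 methyl (5E,7Z,9R,11Z)-9-hydroxy-9-(hydroxymethyl)-8-(tributylstannyl)heptadeca-5,7,11-trienoate
Product: 14 methyl (5E,7Z,9R,11Z)-9-formyl-9-hydroxy-8-(tributylstannyl)heptadeca-5,7,11-trienoate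
Conditions: SO3·pyridine, DMSO, i-Pr2NEt, CH2Cl2, 0 °C
Reagents that add atoms: none
Why: Parikh–Doering oxidation of the primary alcohol; the tertiary alcohol cannot be oxidised and the basic, non-acidic medium spares the alkenylstannane.

Step 9
Reactants: 15 methyl 2-[bis(2,2,2-trifluoroethoxy)phosphoryl]acetate
Product: 17 methyl 2-[bis(2,2,2-trifluoroethoxy)phosphoryl]-2-bromoacetate, via dibromophosphonate 16 (not isolated)
Conditions: Br2, NaOH, H2O, 0 °C; then SnCl2·2H2O, EtOH/H2O, 0 °C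
Reagents that add atoms: bromine, BrBr
Why: Hypobromite dibromination of the active methylene followed by selective reductive monodebromination with SnCl2, the standard route to monohalogenated phosphonoacetates.

Step 10
Reactants: 14 methyl (5E,7Z,9R,11Z)-9-formyl-9-hydroxy-8-(tributylstannyl)heptadeca-5,7,11-trienoate; 17 methyl 2-[bis(2,2,2-trifluoroethoxy)phosphoryl]-2-bromoacetate
Product: 19 methyl (5E,7Z)-8-[(2R)-4-bromo-2-[(2Z)-oct-2-en-1-yl]-5-oxo-2,5-dihydrofuran-2-yl]-8-(tributylstannyl)octa-5,7-dienoate, via open-chain hydroxy ester 18 (not isolated)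
Conditions: 17, KOt-Bu, 18-crown-6, THF, −78 °C; then 14, −78 to 0 °C; silica gel, CH2Cl2
Reagents that add atoms: none
Why: Horner–Wadsworth–Emmons olefination with the bis(trifluoroethyl) bromophosphonate is kinetically controlled to put the ester cis to the aldehyde residue (E-bromoacrylate), and that isomer alone is trapped by the tertiary hydroxyl as the butenolide, which fixes C9 cis to C12 on the C10=C11 bond.

Step 11
Reactants: 19 methyl (5E,7Z)-8-[(2R)-4-bromo-2-[(2Z)-oct-2-en-1-yl]-5-oxo-2,5-dihydrofuran-2-yl]-8-(tributylstannyl)octa-5,7-dienoate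
Product: 21 12-methyl 1-(triethylsilyl) (2E,4R,5Z,7E)-2-bromo-4-[(2Z)-oct-2-en-1-yl]-5-(tributylstannyl)-4-[(triethylsilyl)oxy]dodeca-2,5,7-trienedioate, via lithium carboxylate 20 (not isolated)
Conditions: LiOH·H2O (1.05 equiv), THF/H2O, 0 °C; evaporate, toluene azeotrope; TESOTf, 2,6-lutidine, CH2Cl2, −78 to 0 °C
Reagents that add atoms: lithium hydroxide, [Li+].[OH-]; triethylsilyl trifluoromethanesulfonate, CC[Si](CC)(CC)OS(=O)(=O)C(F)(F)F
Why: Saponification then silylation: the bromine-activated unsaturated γ-lactone should be attacked by hydroxide faster than the remote methyl ester, and the silyl triflate caps both the carboxylate and the tertiary alkoxide so that the ring cannot re-form.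

Step 12
Reactants: 21 12-methyl 1-(triethylsilyl) (2E,4R,5Z,7E)-2-bromo-4-[(2Z)-oct-2-en-1-yl]-5-(tributylstannyl)-4-[(triethylsilyl)oxy]dodeca-2,5,7-trienedioate
Product: 23 methyl (5E,7Z)-7-[(2R)-4-bromo-2-[(2Z)-oct-2-en-1-yl]-5-oxo-2-[(triethylsilyl)oxy]cyclopent-3-en-1-ylidene]hept-5-enoate, via acid chloride 22 (not isolated)
Conditions: (COCl)2, DMF (cat.), CH2Cl2, 0 °C; evaporate; Pd2(dba)3 (cat.), P(2-furyl)3, THF, rt
Reagents that add atoms: none
Why: Oxalyl chloride with catalytic DMF turns the silyl ester into acid chloride 22 under neutral conditions; zerovalent palladium then inserts into the C(acyl)–Cl bond, the alkenyl group on C8 passes from tin to palladium intramolecularly with retention, and reductive elimination from the six-membered acyl(alkenyl)palladacycle forms the C9–C8 bond. The closest known reaction type is the ketone-forming Stille coupling of acid chlorides with alkenylstannanes, which is also used intramolecularly for cyclic enones. The cyclopentenone ring (C8–C12) is closed as a 5-exo-trig acyl substitution at C9, made possible by the E geometry of C10=C11 that holds C9 cis to C12. No stereocentre is created: C12 is untouched, and the 7Z geometry is that of the stannane from step 7, carried over by stereoretentive transmetalation. The step needs chemoselection for the acyl chloride over the C10–Br bond and over the C12 silyl ether; the much faster oxidative addition of acid chlorides at room temperature, the intramolecular transmetalation (no stannane is left once the ring is closed) and the hindered triethylsilyl ether should secure it.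

Step 13
Reactants: 23 methyl (5E,7Z)-7-[(2R)-4-bromo-2-[(2Z)-oct-2-en-1-yl]-5-oxo-2-[(triethylsilyl)oxy]cyclopent-3-en-1-ylidene]hept-5-enoate
Product: 24 methyl (5E,7Z)-7-[(2R)-4-bromo-2-hydroxy-2-[(2Z)-oct-2-en-1-yl]-5-oxocyclopent-3-en-1-ylidene]hept-5-enoate (the target)
Conditions: HF·pyridine, pyridine, THF, 0 °C
Reagents that add atoms: none
Why: Fluoride-mediated cleavage of the tertiary silyl ether under buffered conditions that should spare the cross-conjugated dienone, the vinyl bromide and the methyl ester.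

Compound list
1 | 2-bromoprop-2-en-1-ol | OCC(Br)=C | starting material
2 | ethynyl(trimethyl)silane | C#C[Si](C)(C)C | starting material
3 | 2-methylidene-4-(trimethylsilyl)but-3-yn-1-ol | OCC(=C)C#C[Si](C)(C)C | intermediate
4 | [(2S)-2-[(trimethylsilyl)ethynyl]oxiran-2-yl]methanol | OC[C@@]1(C#C[Si](C)(C)C)CO1 | intermediate
5 | hept-1-yne | CCCCCC#C | starting material
6 | (2S)-2-[(trimethylsilyl)ethynyl]dec-4-yne-1,2-diol | OC[C@@](O)(C#C[Si](C)(C)C)CC#CCCCCC | intermediate
7 | (2S,4Z)-2-[(trimethylsilyl)ethynyl]dec-4-ene-1,2-diol | OC[C@@](O)(C#C[Si](C)(C)C)C/C=C\CCCCC | intermediate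
8 | methyl hex-5-ynoate | C#CCCCC(=O)OC | starting material
9 | chloro[(1E)-6-methoxy-6-oxohex-1-en-1-yl]zirconocene | COC(=O)CCC/C=C/[Zr](Cl)(C1C=CC=C1)C1C=CC=C1 | intermediate
10 | methyl (5E)-6-iodohex-5-enoate | COC(=O)CCC/C=C/I | intermediate
11 | (2S,4Z)-2-ethynyldec-4-ene-1,2-diol | OC[C@@](O)(C#C)C/C=C\CCCCC | intermediate
12 | methyl (5E,9S,11Z)-9-hydroxy-9-(hydroxymethyl)heptadeca-5,11-dien-7-ynoate | OC[C@@](O)(C#C/C=C/CCCC(=O)OC)C/C=C\CCCCC | intermediate
13 | methyl (5E,7Z,9R,11Z)-9-hydroxy-9-(hydroxymethyl)-8-(tributylstannyl)heptadeca-5,7,11-trienoate | OC[C@@](O)(/C(=C/C=C/CCCC(=O)OC)[Sn](CCCC)(CCCC)CCCC)C/C=C\CCCCC | intermediate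
14 | methyl (5E,7Z,9R,11Z)-9-formyl-9-hydroxy-8-(tributylstannyl)heptadeca-5,7,11-trienoate | O=C[C@@](O)(/C(=C/C=C/CCCC(=O)OC)[Sn](CCCC)(CCCC)CCCC)C/C=C\CCCCC | intermediate
15 | methyl 2-[bis(2,2,2-trifluoroethoxy)phosphoryl]acetate | COC(=O)CP(=O)(OCC(F)(F)F)OCC(F)(F)F | starting material
16 | methyl 2-[bis(2,2,2-trifluoroethoxy)phosphoryl]-2,2-dibromoacetate | COC(=O)C(Br)(Br)P(=O)(OCC(F)(F)F)OCC(F)(F)F | intermediate
17 | methyl 2-[bis(2,2,2-trifluoroethoxy)phosphoryl]-2-bromoacetate | COC(=O)C(Br)P(=O)(OCC(F)(F)F)OCC(F)(F)F | intermediate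
18 | dimethyl (2E,4R,5Z,7E)-2-bromo-4-hydroxy-4-[(2Z)-oct-2-en-1-yl]-5-(tributylstannyl)dodeca-2,5,7-trienedioate | CCCCC/C=C\C[C@@](O)(/C=C(/Br)C(=O)OC)/C(=C/C=C/CCCC(=O)OC)[Sn](CCCC)(CCCC)CCCC | intermediate
19 | methyl (5E,7Z)-8-[(2R)-4-bromo-2-[(2Z)-oct-2-en-1-yl]-5-oxo-2,5-dihydrofuran-2-yl]-8-(tributylstannyl)octa-5,7-dienoate | CCCCC/C=C\C[C@@]1(/C(=C/C=C/CCCC(=O)OC)[Sn](CCCC)(CCCC)CCCC)OC(=O)C(Br)=C1 | intermediate
20 | lithium (2E,4R,5Z,7E)-2-bromo-4-hydroxy-12-methoxy-4-[(2Z)-oct-2-en-1-yl]-12-oxo-5-(tributylstannyl)dodeca-2,5,7-trienoate | CCCCC/C=C\C[C@@](O)(/C=C(/Br)C(=O)[O-])/C(=C/C=C/CCCC(=O)OC)[Sn](CCCC)(CCCC)CCCC.[Li+] | intermediate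
21 | 12-methyl 1-(triethylsilyl) (2E,4R,5Z,7E)-2-bromo-4-[(2Z)-oct-2-en-1-yl]-5-(tributylstannyl)-4-[(triethylsilyl)oxy]dodeca-2,5,7-trienedioate | CCCCC/C=C\C[C@@](O[Si](CC)(CC)CC)(/C=C(/Br)C(=O)O[Si](CC)(CC)CC)/C(=C/C=C/CCCC(=O)OC)[Sn](CCCC)(CCCC)CCCC | intermediate
22 | methyl (5E,7Z,9R,10E)-11-bromo-12-chloro-9-[(2Z)-oct-2-en-1-yl]-12-oxo-8-(tributylstannyl)-9-[(triethylsilyl)oxy]dodeca-5,7,10-trienoate | CCCCC/C=C\C[C@@](O[Si](CC)(CC)CC)(/C=C(/Br)C(Cl)=O)/C(=C/C=C/CCCC(=O)OC)[Sn](CCCC)(CCCC)CCCC | intermediate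
23 | methyl (5E,7Z)-7-[(2R)-4-bromo-2-[(2Z)-oct-2-en-1-yl]-5-oxo-2-[(triethylsilyl)oxy]cyclopent-3-en-1-ylidene]hept-5-enoate | CCCCC/C=C\C[C@@]1(O[Si](CC)(CC)CC)C=C(Br)C(=O)/C1=C\C=C\CCCC(=O)OC | intermediate
24 | methyl (5E,7Z)-7-[(2R)-4-bromo-2-hydroxy-2-[(2Z)-oct-2-en-1-yl]-5-oxocyclopent-3-en-1-ylidene]hept-5-enoate | CCCCC/C=C\C[C@@]1(O)C=C(Br)C(=O)/C1=C\C=C\CCCC(=O)OC | target

Total step count: 13. Longest linear sequence: 11 steps (steps 1–4, 6–8 and 10–13; steps 5 and 9 prepare the side-chain iodide 10 and the phosphonate 17).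

Steps most likely to fail

1. Step 12 (key step). Transmetalation at the fully substituted C8, next to the silylated quaternary C12, may be slow. Zerovalent palladium could then insert into the C10–Br bond, or the acid chloride could attack the C12 silyl ether, with loss of the silyl group and return to the lactone. Fallback (sets out from 19, comes back at 24): the ring is closed at the aldehyde oxidation level with chromium instead of palladium. Iododestannylation of 19 (I2, CH2Cl2, 0 °C) should give methyl (5E,7Z)-8-[(2R)-4-bromo-2-[(2Z)-oct-2-en-1-yl]-5-oxo-2,5-dihydrofuran-2-yl]-8-iodoocta-5,7-dienoate F1. Reduction of the activated lactone with i-Bu2AlH (1.0 equiv, CH2Cl2, −78 °C) should give the lactol methyl (5E,7Z)-8-[(2R)-4-bromo-5-hydroxy-2-[(2Z)-oct-2-en-1-yl]-2,5-dihydrofuran-2-yl]-8-iodoocta-5,7-dienoate F2. An intramolecular Nozaki–Hiyama–Kishi reaction (CrCl2, NiCl2 cat., DMF/THF, rt) on the open hydroxy-enal form of F2 closes the same C9–C8 bond with retention at C8, to methyl (5E,7E)-7-[(2R)-4-bromo-2,5-dihydroxy-2-[(2Z)-oct-2-en-1-yl]cyclopent-3-en-1-ylidene]hept-5-enoate F3 (same exocyclic geometry as 24; the descriptor changes only by priority). MnO2 in CH2Cl2 then oxidises the secondary allylic alcohol to 24.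

2. Step 7. The conjugated enyne, and the diene formed from it, may sequester the ruthenium catalyst, and the hindered tertiary carbinol may lose regiocontrol, so that tin is delivered to C7 or conversion stalls. Fallback (sets out from 12, comes back at 13): an O-directed free-radical hydrostannation (Ph3SnH, Et3B cat., trace air, toluene, rt) should give methyl (5E,7Z,9R,11Z)-9-hydroxy-9-(hydroxymethyl)-8-(triphenylstannyl)heptadeca-5,7,11-trienoate F4. Iodinolysis (I2, CH2Cl2, 0 °C) gives methyl (5E,7Z,9R,11Z)-9-hydroxy-9-(hydroxymethyl)-8-iodoheptadeca-5,7,11-trienoate F5. Stannylation of F5 with Bu3SnSnBu3 and Pd(PPh3)4 (cat.) in toluene returns 13 with retention.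

3. Step 11. Hydroxide may also saponify the C1 methyl ester, and incomplete silylation of the tertiary alkoxide would let the hydroxy ester close back to the lactone. Fallback (sets out from 13, comes back at 21): the tertiary hydroxyl is protected before the olefination, so no lactone forms and no hydrolysis is needed. TESOTf and 2,6-lutidine convert 13 into methyl (5E,7Z,9R,11Z)-8-(tributylstannyl)-9-[(triethylsilyl)oxy]-9-{[(triethylsilyl)oxy]methyl}heptadeca-5,7,11-trienoate F6. Swern conditions ((COCl)2, DMSO, Et3N, −78 to −20 °C) oxidise the primary silyl ether directly to methyl (5E,7Z,9R,11Z)-9-formyl-8-(tributylstannyl)-9-[(triethylsilyl)oxy]heptadeca-5,7,11-trienoate F7. Horner–Wadsworth–Emmons olefination follows, with tert-butyl 2-[bis(2,2,2-trifluoroethoxy)phosphoryl]-2-bromoacetate F8 (made as in step 9 from the tert-butyl phosphonoacetate; KOt-Bu, 18-crown-6, THF, −78 °C). It should give 1-tert-butyl 12-methyl (2E,4R,5Z,7E)-2-bromo-4-[(2Z)-oct-2-en-1-yl]-5-(tributylstannyl)-4-[(triethylsilyl)oxy]dodeca-2,5,7-trienedioate F9. TESOTf and 2,6-lutidine then exchange the tert-butyl ester for the triethylsilyl ester, which is 21.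

Further compounds
F1 | step 12 | methyl (5E,7Z)-8-[(2R)-4-bromo-2-[(2Z)-oct-2-en-1-yl]-5-oxo-2,5-dihydrofuran-2-yl]-8-iodoocta-5,7-dienoate | CCCCC/C=C\C[C@@]1(/C(I)=C/C=C/CCCC(=O)OC)OC(=O)C(Br)=C1
F2 | step 12 | methyl (5E,7Z)-8-[(2R)-4-bromo-5-hydroxy-2-[(2Z)-oct-2-en-1-yl]-2,5-dihydrofuran-2-yl]-8-iodoocta-5,7-dienoate | CCCCC/C=C\C[C@@]1(/C(I)=C/C=C/CCCC(=O)OC)OC(O)C(Br)=C1
F3 | step 12 | methyl (5E,7E)-7-[(2R)-4-bromo-2,5-dihydroxy-2-[(2Z)-oct-2-en-1-yl]cyclopent-3-en-1-ylidene]hept-5-enoate | CCCCC/C=C\C[C@@]1(O)C=C(Br)C(O)/C1=C\C=C\CCCC(=O)OC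
F4 | step 7 | methyl (5E,7Z,9R,11Z)-9-hydroxy-9-(hydroxymethyl)-8-(triphenylstannyl)heptadeca-5,7,11-trienoate | OC[C@@](O)(/C(=C/C=C/CCCC(=O)OC)[Sn](c1ccccc1)(c1ccccc1)c1ccccc1)C/C=C\CCCCC
F5 | step 7 | methyl (5E,7Z,9R,11Z)-9-hydroxy-9-(hydroxymethyl)-8-iodoheptadeca-5,7,11-trienoate | OC[C@@](O)(/C(I)=C/C=C/CCCC(=O)OC)C/C=C\CCCCC
F6 | step 11 | methyl (5E,7Z,9R,11Z)-8-(tributylstannyl)-9-[(triethylsilyl)oxy]-9-{[(triethylsilyl)oxy]methyl}heptadeca-5,7,11-trienoate | CC[Si](CC)(CC)OC[C@@](O[Si](CC)(CC)CC)(/C(=C/C=C/CCCC(=O)OC)[Sn](CCCC)(CCCC)CCCC)C/C=C\CCCCC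
F7 | step 11 | methyl (5E,7Z,9R,11Z)-9-formyl-8-(tributylstannyl)-9-[(triethylsilyl)oxy]heptadeca-5,7,11-trienoate | O=C[C@@](O[Si](CC)(CC)CC)(/C(=C/C=C/CCCC(=O)OC)[Sn](CCCC)(CCCC)CCCC)C/C=C\CCCCC
F8 | step 11 | tert-butyl 2-[bis(2,2,2-trifluoroethoxy)phosphoryl]-2-bromoacetate | CC(C)(C)OC(=O)C(Br)P(=O)(OCC(F)(F)F)OCC(F)(F)F
F9 | step 11 | 1-tert-butyl 12-methyl (2E,4R,5Z,7E)-2-bromo-4-[(2Z)-oct-2-en-1-yl]-5-(tributylstannyl)-4-[(triethylsilyl)oxy]dodeca-2,5,7-trienedioate | CCCCC/C=C\C[C@@](O[Si](CC)(CC)CC)(/C=C(/Br)C(=O)OC(C)(C)C)/C(=C/C=C/CCCC(=O)OC)[Sn](CCCC)(CCCC)CCCC
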